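**Retrosynthetic overview**

1. Target 17 ⇐ 16 (palladium deallylation) ⇐ 15 (reduction of the ring B ester only) ⇐ 13 (O-prenylation). Ring A is bought as 1 and carried through.
2. Feature: ring B carries oxygens on C1′ (diaryl ether), C4′ (OMe) and C6′ (prenyloxy), with the C4′ and C6′ oxygens meta, and a one-carbon branch on C2′. This is the pattern of a folded six-carbon chain C1′–C6′ in which C1′ is an aryloxy-substituted methylene and C2′ a keto ester carbon.
3. Key disconnection of 13: C5′–C6′ (terminal acylation of silyl dienol ether 10 by aryloxyacetyl chloride 6) and C1′–C2′ (aldol closure, then aromatisation). The O–C1′ bond is made earlier by alkylation at an sp3 carbon.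
4. 6 ⇐ 1 (mono-allylation, O-alkylation with 3, acidolysis, acid chloride); 10 ⇐ 2-methoxypropene 7 + methyl chlorooxoacetate 8, then silylation.
5. Ring order: ring A is present from the start; ring B is formed in step 7.

Key step: step 7

Remark: ring B is numbered C1′ (carbon bearing the diaryl ether oxygen), C2′ (branch carbon), C4′ (OMe carbon) and C6′ (prenyloxy carbon); 1 is assumed to be purchasable.

**Route**

Step 1
Reactants: 1 methyl 2,6-dihydroxy-4-methylbenzoate
Product: 2 methyl 2-hydroxy-4-methyl-6-(prop-2-en-1-yloxy)benzoate
Conditions: allyl bromide (1.05 equiv), K2CO3 (1.1 equiv), acetone, 50 °C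
Reagents that add atoms: allyl bromide, C=CCBr
Why: Williamson ether synthesis in which, after the first O-allylation, the remaining phenol is held in a hydrogen bond to the ester carbonyl, so one equivalent of bromide should give mainly the mono-ether; allyl is chosen because it should survive acid, acid chloride formation, DBU and hydride and be removable at the end without harming the prenyl ether.

Step 2
Reactants: 2 methyl 2-hydroxy-4-methyl-6-(prop-2-en-1-yloxy)benzoate; 3 tert-butyl bromoacetate
Product: 4 methyl 2-(2-tert-butoxy-2-oxoethoxy)-4-methyl-6-(prop-2-en-1-yloxy)benzoate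
Conditions: Cs2CO3 (1.5 equiv), DMF, 50 °C
Reagents that add atoms: none
Why: Williamson O-alkylation of the chelated phenol by a reactive α-bromo ester, which sets the O–C1′ bond of the future diaryl ether as an ordinary sp3 C–O bond; carbonate is too weak a base to start a Dieckmann closure onto the ring A ester.

Step 3
Reactants: 4 methyl 2-(2-tert-butoxy-2-oxoethoxy)-4-methyl-6-(prop-2-en-1-yloxy)benzoate
Product: 5 [2-(methoxycarbonyl)-5-methyl-3-(prop-2-en-1-yloxy)phenoxy]acetic acid
Conditions: CF3CO2H/CH2Cl2 (1:3), rt
Reagents that add atoms: none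
Why: Acidolysis of the tert-butyl ester through the tert-butyl cation (lost as isobutene) frees the aryloxyacetic acid, while the hindered methyl benzoate and the allyl ether are inert to CF3CO2H.

Step 4
Reactants: 5 [2-(methoxycarbonyl)-5-methyl-3-(prop-2-en-1-yloxy)phenoxy]acetic acid
Product: 6 [2-(methoxycarbonyl)-5-methyl-3-(prop-2-en-1-yloxy)phenoxy]acetyl chloride
Conditions: (COCl)2 (1.5 equiv), DMF (cat.), CH2Cl2, 0 °C → rt; evaporated with toluene and used crude
Reagents that add atoms: oxalyl chloride, O=C(Cl)C(Cl)=O
Why: Acid chloride formation through the Vilsmeier-type chloroiminium salt from DMF and oxalyl chloride, all by-products being gases, so the crude chloride is free of reagent before it meets the diene.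

Step 5
Reactants: 7 2-methoxypropene; 8 methyl chlorooxoacetate
Product: 9 methyl (3E)-4-methoxy-2-oxopent-3-enoate
Conditions: pyridine (1.2 equiv), CH2Cl2, 0 °C → rt (7 in excess, 1.5 equiv)
Reagents that add atoms: none
Why: Electrophilic acylation of an enol ether at its terminal carbon by the very reactive oxalyl monochloride, followed by loss of a proton to pyridine, the standard entry to β-alkoxy enones; the more stable E isomer, with the ketone and the methyl group cis, is expected.

Step 6
Reactants: 9 methyl (3E)-4-methoxy-2-oxopent-3-enoate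
Product: 10 methyl (2Z)-4-methoxy-2-[(trimethylsilyl)oxy]penta-2,4-dienoate
Conditions: Me3SiOSO2CF3 (1.2 equiv), Et3N (1.5 equiv), Et2O, 0 °C → rt; ammonium salt layer separated, bulb-to-bulb distillation, used at once
Reagents that add atoms: trimethylsilyl trifluoromethanesulfonate, C[Si](C)(C)OS(=O)(=O)C(F)(F)F
Why: Soft vinylogous enolisation, in which O-silylation of the ketone gives a 1-silyloxy-3-methoxyallyl cation whose only acidic protons are on the C5 methyl group, so Et3N should deliver the cross-conjugated silyl dienol ether; the C2=C3 geometry is immaterial because that bond is lost in step 7.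

Step 7
Reactants: 6 [2-(methoxycarbonyl)-5-methyl-3-(prop-2-en-1-yloxy)phenoxy]acetyl chloride; 10 methyl (2Z)-4-methoxy-2-[(trimethylsilyl)oxy]penta-2,4-dienoate
Product: 13 methyl 2-[2-hydroxy-4-methoxy-6-(methoxycarbonyl)phenoxy]-4-methyl-6-(prop-2-en-1-yloxy)benzoate, via acyclic dioxoheptenoate 11 (not isolated), via cyclohexenone aldol adduct 12 (not isolated)
Conditions: 10 (1.3 equiv), ZnCl2 (1 M in Et2O, 20 mol %), CH2Cl2, −40 °C → rt; volatiles (Me3SiCl) removed in vacuo; then DBU (3 equiv), THF, 0 → 40 °C; 1 M HCl work-up
Reagents that add atoms: none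
Why: Proposed new method: ZnCl2-assisted Mukaiyama-type C-acylation of the silyl dienol ether at its terminal CH2 by the aryloxyacetyl chloride forms C5′–C6′ with loss of Me3SiCl and gives the push–pull enone 11, whose C3′=C4′ geometry equilibrates; DBU then forms, beside the more stable but unproductive C5′ anion, the C1′ enolate, which adds to the α-keto ester carbonyl C2′, and adduct 12 loses water (E1cB) and tautomerises to the phenol. The closest known reactions are the terminal acylation of 1,3-dioxygenated silyl dienol ethers by acid chlorides and the base-induced aldol aromatisation of 3,5-dioxo chains (heptane-2,4,6-trione to orcinol); new here are the ester-bearing diene, the keto ester acceptor and the aryloxy-substituted nucleophilic carbon. Ring B closes by a 6-(enolendo)-exo-trig aldol, the only six-membered closure open to any enolisable carbon of 11. No stereocentre survives, the two of 12 being destroyed on aromatisation. The step needs acylation at the terminal carbon and not at C3′, which the unhindered CH2 and the methoxy-stabilised cation formed by attack there should secure, and it needs attack of C1′ on C2′ in preference to Dieckmann closure onto the ring A ester, which the much higher electrophilicity of the keto ester carbonyl, the two ortho oxygens shielding the ring A ester and the irreversible aromatisation should secure. The C4′ methyl enol ether excludes pyranone formation and leaves the C6′ hydroxyl as the only free phenol of ring B.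

Step 8
Reactants: 13 methyl 2-[2-hydroxy-4-methoxy-6-(methoxycarbonyl)phenoxy]-4-methyl-6-(prop-2-en-1-yloxy)benzoate; 14 1-bromo-3-methylbut-2-ene
Product: 15 methyl 2-[4-methoxy-2-(methoxycarbonyl)-6-(3-methylbut-2-en-1-yloxy)phenoxy]-4-methyl-6-(prop-2-en-1-yloxy)benzoate
Conditions: K2CO3 (1.5 equiv), acetone, rt
Reagents that add atoms: none
Why: Williamson ether synthesis on the only free phenol (C6′–OH), an SN2 O-alkylation by the primary allylic bromide that phenoxides undergo cleanly at room temperature under carbonate.

Step 9
Reactants: 15 methyl 2-[4-methoxy-2-(methoxycarbonyl)-6-(3-methylbut-2-en-1-yloxy)phenoxy]-4-methyl-6-(prop-2-en-1-yloxy)benzoate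
Product: 16 methyl 2-[2-(hydroxymethyl)-4-methoxy-6-(3-methylbut-2-en-1-yloxy)phenoxy]-4-methyl-6-(prop-2-en-1-yloxy)benzoate
Conditions: i-Bu2AlH (2.2 equiv), CH2Cl2, −78 °C; aq. potassium sodium tartrate (KNaC4H4O6) work-up
Reagents that add atoms: none
Why: Chemoselective ester reduction on steric grounds, since the ring B ester has one ortho substituent and is open from the face of its ring, whereas the ring A ester is twisted out of plane between two ortho oxygens that cover both faces of its carbonyl, so a bulky aluminium hydride at low temperature should reduce only the ring B ester to the benzylic alcohol.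

Step 10
Reactants: 16 methyl 2-[2-(hydroxymethyl)-4-methoxy-6-(3-methylbut-2-en-1-yloxy)phenoxy]-4-methyl-6-(prop-2-en-1-yloxy)benzoate
Product: 17 methyl 2-hydroxy-6-[2-(hydroxymethyl)-4-methoxy-6-(3-methylbut-2-en-1-yloxy)phenoxy]-4-methylbenzoate
Conditions: Pd(PPh3)4 (5 mol %), morpholine (5 equiv), THF, rt
Reagents that add atoms: none
Why: Tsuji–Trost-type deallylation, in which zerovalent palladium ionises the unsubstituted allyl ether (leaving group the ester-stabilised salicylate phenoxide) much faster than the trisubstituted prenyl ether of the less acidic ring B phenol, and morpholine traps the π-allyl complex irreversibly.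

**Compound list**

1 | methyl 2,6-dihydroxy-4-methylbenzoate | COC(=O)c1c(O)cc(C)cc1O | starting material
2 | methyl 2-hydroxy-4-methyl-6-(prop-2-en-1-yloxy)benzoate | COC(=O)c1c(O)cc(C)cc1OCC=C | intermediate
3 | tert-butyl bromoacetate | CC(C)(C)OC(=O)CBr | starting material
4 | methyl 2-(2-tert-butoxy-2-oxoethoxy)-4-methyl-6-(prop-2-en-1-yloxy)benzoate | COC(=O)c1c(OCC=C)cc(C)cc1OCC(=O)OC(C)(C)C | intermediate
5 | [2-(methoxycarbonyl)-5-methyl-3-(prop-2-en-1-yloxy)phenoxy]acetic acid | COC(=O)c1c(OCC=C)cc(C)cc1OCC(O)=O | intermediate
6 | [2-(methoxycarbonyl)-5-methyl-3-(prop-2-en-1-yloxy)phenoxy]acetyl chloride | COC(=O)c1c(OCC=C)cc(C)cc1OCC(Cl)=O | intermediate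
7 | 2-methoxypropene | C=C(C)OC | starting material
8 | methyl chlorooxoacetate | COC(=O)C(Cl)=O | starting material
9 | methyl (3E)-4-methoxy-2-oxopent-3-enoate | COC(=O)C(=O)/C=C(C)/OC | intermediate
10 | methyl (2Z)-4-methoxy-2-[(trimethylsilyl)oxy]penta-2,4-dienoate | COC(=O)/C(O[Si](C)(C)C)=C/C(OC)=C | intermediate
11 | methyl (3E)-4-methoxy-7-[2-(methoxycarbonyl)-5-methyl-3-(prop-2-en-1-yloxy)phenoxy]-2,6-dioxohept-3-enoate (the E isomer is the one that closes; the geometry equilibrates) | COC(=O)C(=O)/C=C(/OC)CC(=O)COc1cc(C)cc(OCC=C)c1C(=O)OC | intermediate (not isolated)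
12 | methyl 1-hydroxy-3-methoxy-6-[2-(methoxycarbonyl)-5-methyl-3-(prop-2-en-1-yloxy)phenoxy]-5-oxocyclohex-2-ene-1-carboxylate (racemic mixture of diastereomers, both centres lost on aromatisation) | COC(=O)C1(O)C=C(OC)CC(=O)C1Oc1cc(C)cc(OCC=C)c1C(=O)OC | intermediate (not isolated)
13 | methyl 2-[2-hydroxy-4-methoxy-6-(methoxycarbonyl)phenoxy]-4-methyl-6-(prop-2-en-1-yloxy)benzoate | COC(=O)c1c(OCC=C)cc(C)cc1Oc1c(O)cc(OC)cc1C(=O)OC | intermediate
14 | 1-bromo-3-methylbut-2-ene (prenyl bromide) | CC(C)=CCBr | starting material
15 | methyl 2-[4-methoxy-2-(methoxycarbonyl)-6-(3-methylbut-2-en-1-yloxy)phenoxy]-4-methyl-6-(prop-2-en-1-yloxy)benzoate | COC(=O)c1c(OCC=C)cc(C)cc1Oc1c(OCC=C(C)C)cc(OC)cc1C(=O)OC | intermediate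
16 | methyl 2-[2-(hydroxymethyl)-4-methoxy-6-(3-methylbut-2-en-1-yloxy)phenoxy]-4-methyl-6-(prop-2-en-1-yloxy)benzoate | COC(=O)c1c(OCC=C)cc(C)cc1Oc1c(CO)cc(OC)cc1OCC=C(C)C | intermediate
17 | methyl 2-hydroxy-6-[2-(hydroxymethyl)-4-methoxy-6-(3-methylbut-2-en-1-yloxy)phenoxy]-4-methylbenzoate | COC(=O)c1c(O)cc(C)cc1Oc1c(CO)cc(OC)cc1OCC=C(C)C | target

**Step count and risks**

Total steps: 10. Longest linear sequence: 8 (steps 1–4, then 7–10, from 1); the diene branch (steps 5 and 6) joins at step 7.

Steps most likely to fail:

1. Step 7 (proposed new method). The ester-deactivated diene may be acylated too slowly, or the C1′ enolate may close onto the ring A ester (Dieckmann closure to a benzofuranone), or the aldol may stall at the C5′ anion. The fallback forms the diaryl ether by copper catalysis and uses known chemistry throughout. It sets out from 2 and returns at 15, bypassing steps 3–8. Commercial methyl 3-hydroxy-5-methoxybenzoate is brominated ortho to the phenol with NBS and catalytic i-Pr2NH in CH2Cl2 at 0 °C. Of the two ortho positions, the one between OH and the ester is also para to OMe and should be preferred, giving methyl 2-bromo-3-hydroxy-5-methoxybenzoate F1. O-Prenylation with 14 (K2CO3, acetone) should give methyl 2-bromo-5-methoxy-3-(3-methylbut-2-en-1-yloxy)benzoate F2. Ullmann coupling of F2 with phenol 2 (CuI, monovalent copper, 10 mol %, N,N-dimethylglycine, Cs2CO3, dioxane, 100 °C), helped by the ortho ester on the bromide, should give 15.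

2. Step 9. Discrimination between the two methyl esters may be incomplete (partial reduction of the ring A ester), or the reduction may halt at the aldehyde. The fallback sets out from 15 and returns at 16. LiOH (THF/H2O, rt) should saponify only the ring B ester, because hydroxide addition to the di-ortho-substituted ring A ester is blocked, giving 5-methoxy-2-[2-(methoxycarbonyl)-5-methyl-3-(prop-2-en-1-yloxy)phenoxy]-3-(3-methylbut-2-en-1-yloxy)benzoic acid F3. Activation with isobutyl chloroformate and N-methylmorpholine (THF, −15 °C) gives the isobutyl carbonic mixed anhydride F4, and NaBH4 in aqueous THF reduces it to 16; NaBH4 does not touch the methyl ester or the two allylic ethers.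

3. Step 6. The amine may add to the activated enone, or the captodative diene may hydrolyse or oligomerise during isolation. The fallback replaces the silyl dienol ether by a metal dienolate; it sets out from 9 and returns at 11, which then receives the DBU treatment of step 7 to give 13. Compound 9 is added to LiN(SiMe3)2 (THF, −78 °C) to give lithium (2Z)-1,4-dimethoxy-1-oxopenta-2,4-dien-2-olate F5 (2 equiv). Acid chloride 6 (1 equiv) is then added at −78 °C. A vinylogous Claisen acylation at the terminal carbon, as is usual for lithium dienolates of 3-alkoxy enoates, should give 11 as its lithium enolate, with the second equivalent of F5 acting as base, before mild acid quench.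

**Further compounds**

F1 | step 7 | methyl 2-bromo-3-hydroxy-5-methoxybenzoate | COC(=O)c1cc(OC)cc(O)c1Br
F2 | step 7 | methyl 2-bromo-5-methoxy-3-(3-methylbut-2-en-1-yloxy)benzoate | COC(=O)c1cc(OC)cc(OCC=C(C)C)c1Br
F3 | step 9 | 5-methoxy-2-[2-(methoxycarbonyl)-5-methyl-3-(prop-2-en-1-yloxy)phenoxy]-3-(3-methylbut-2-en-1-yloxy)benzoic acid | COC(=O)c1c(OCC=C)cc(C)cc1Oc1c(OCC=C(C)C)cc(OC)cc1C(O)=O
F4 | step 9 | isobutyl carbonic mixed anhydride of F3 | COC(=O)c1c(OCC=C)cc(C)cc1Oc1c(OCC=C(C)C)cc(OC)cc1C(=O)OC(=O)OCC(C)C
F5 | step 6 | lithium (2Z)-1,4-dimethoxy-1-oxopenta-2,4-dien-2-olate | [Li+].COC(=O)/C([O-])=C/C(OC)=C
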